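**Retrosynthetic overview** (atoms numbered in the order of the target SMILES)
- Feature: in the bicyclo[2.2.2]octene, the alkene C2=C3 adjoins bridgehead C4, which carries the lactone α-carbon C5 and its carboxyl C6. This is a γ,δ-unsaturated acid, the retron of an ester-enolate Claisen shift.
- Key disconnection: C4–C5, made by Ireland–Claisen rearrangement of the cis-fused tertiary allylic δ-lactone 25 (C6 tied to O on C2) to the bicyclooctene acid 28; the δ-lactone O8–C6 is then re-closed on C9–OH.
- 25 comes from carbinol 22 by alkoxide-driven translactonisation with silyl capture; 22 from MeCeCl2 addition to enone 21; 21 from Michael addition (C21–C22) of the (R)-cryptone enolate to O-TBS-altholactone 18.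
- 18 comes from diacetone-D-glucose (C20, C9, C10 from the sugar; C12 by PhMgBr addition then SN2 ring closure); (R)-cryptone 5 from isovaleraldehyde and methyl vinyl ketone.
- Ring order: tetrahydrofuran (step 7), pyranone (step 10), cyclohexenone (step 2, separate branch), lactone on C2–O (step 14), bicyclo[2.2.2]octene (step 15), final δ-lactone (step 17).

Key step: step 15

Remark (assumption): the diarylprolinol ether catalyst of step 1 is taken to follow its usual enamine face-shielding model, so that the (R)-catalyst gives (R)-3.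

**Step 1**
Reactants: 1 isovaleraldehyde; 2 methyl vinyl ketone
Product: 3 (R)-2-isopropyl-5-oxohexanal
Conditions: (R)-2-[methoxy(diphenyl)methyl]pyrrolidine (5 mol %), ethyl 3,4-dihydroxybenzoate (20 mol %), neat, 4 °C
Reagents that add atoms: none
Why: Enamine-catalysed Michael addition of an aldehyde to an enone, in which the E-enamine is attacked on the face remote from the diarylmethyl group and so sets the isopropyl-bearing centre (later C24) as R.

**Step 2**
Reactants: 3 (R)-2-isopropyl-5-oxohexanal
Product: 5 (R)-cryptone, via β-hydroxy ketone 4 (not isolated)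
Conditions: 0.1 M aq KOH, n-Bu4NOH (cat.), Et2O/THF, reflux
Reagents that add atoms: none
Why: Intramolecular aldol condensation of the methyl ketone onto the aldehyde (six-membered ring, E1cB dehydration), fast enough under dilute base to outrun epimerisation of the α-branched aldehyde.

**Step 3**
Reactants: 6 diacetone-D-glucose
Product: 7 1,2:5,6-di-O-isopropylidene-3-O-(2-naphthylmethyl)-α-D-glucofuranose
Conditions: NaH, 2-(bromomethyl)naphthalene, n-Bu4NI (cat.), DMF, 0 °C to rt
Reagents that add atoms: 2-(bromomethyl)naphthalene, BrCc1ccc2ccccc2c1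
Why: Williamson etherification of the only free hydroxyl; the naphthylmethyl (NAP) ether behaves like a benzyl ether in the following steps but is removed oxidatively.

**Step 4**
Reactants: 7 3-O-NAP diacetone glucose
Product: 9 1,2-O-isopropylidene-3-O-(2-naphthylmethyl)-α-D-xylo-pentodialdo-1,4-furanose, via 5,6-diol 8 (not isolated)
Conditions: H5IO6, EtOAc, rt
Reagents that add atoms: none
Why: Periodic acid selectively hydrolyses the terminal (exocyclic) acetonide and cleaves the liberated glycol in the same flask, leaving the ring-fused acetonide and the NAP ether.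

**Step 5**
Reactants: 9 xylo-dialdose
Product: 10 (5S)-1,2-O-isopropylidene-3-O-(2-naphthylmethyl)-5-C-phenyl-α-D-xylofuranose (L-ido-type carbinol)
Conditions: PhMgBr, THF, −78 to 0 °C; aq NH4Cl
Reagents that add atoms: phenylmagnesium bromide, Br[Mg]c1ccccc1
Why: Chelation-controlled Grignard addition in which magnesium bridges the aldehyde oxygen and the furanose ring oxygen and phenyl attacks anti to C3 with its cis ether, which should favour the 5S carbinol (the minor 5R epimer is removed by chromatography).

**Step 6**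
Reactants: 10 L-ido-type carbinol
Product: 11 5-O-mesylate of 10
Conditions: MsCl, Et3N, CH2Cl2, −20 to 0 °C
Reagents that add atoms: methanesulfonyl chloride, CS(=O)(=O)Cl
Why: Sulfonylation of the single free hydroxyl with retention; the β-oxygen keeps the benzylic mesylate from ionising, and it is used without storage.

**Step 7**
Reactants: 11 benzylic mesylate
Product: 13 (2R,3R,4S,5R)-5-(dimethoxymethyl)-4-(2-naphthylmethoxy)-2-phenyloxolan-3-ol, via acyclic dimethyl acetal 12 (not isolated)
Conditions: CSA (0.2 equiv), MeOH, 60 °C; then NaHCO3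
Reagents that add atoms: methanol, CO
Why: Acid methanolysis removes the acetonide and gives methyl furanosides in equilibrium with acyclic acetal 12, whose free C2 hydroxyl displaces the mesylate in a 5-exo-tet SN2 reaction (the known route from 5-O-sulfonyl pentoses to 2,5-anhydro sugars), so that C12 is inverted and phenyl ends trans to the neighbouring hydroxyl and cis to the acetal carbon; a chloride-free acid avoids double inversion.

**Step 8**
Reactants: 13 NAP ether
Product: 14 (2R,3S,4S,5R)-2-(dimethoxymethyl)-5-phenyloxolane-3,4-diol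
Conditions: DDQ, CH2Cl2/pH 7 buffer (10:1), rt
Reagents that add atoms: none
Why: Oxidative cleavage of the electron-rich naphthylmethyl ether by DDQ, which leaves the acetal, the free hydroxyl and the less easily oxidised 2-phenyl-tetrahydrofuran C–H untouched.

**Step 9**
Reactants: 14 diol dimethyl acetal
Product: 15 (2R,3S,4S,5R)-3,4-dihydroxy-5-phenyloxolane-2-carbaldehyde
Conditions: TFA/H2O (1:1), rt; evaporation from toluene
Reagents that add atoms: water, O
Why: Acid hydrolysis of the dimethyl acetal; neither hydroxyl can form a hemiacetal with the aldehyde (one would give a four-membered ring, the other is trans), and the aldehyde is used at once to avoid epimerisation at C20.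

**Step 10**
Reactants: 15 aldehyde
Product: 17 (+)-altholactone, via Z-enoate 16 (not isolated)
Conditions: Ph3P=CHCO2Me, MeOH, 0 °C to rt; then p-TsOH·H2O (cat.), CH2Cl2, rt
Reagents that add atoms: methyl (triphenylphosphoranylidene)acetate, COC(=O)C=P(c1ccccc1)(c1ccccc1)c1ccccc1
Why: Wittig olefination of an α-alkoxy aldehyde with a stabilised ylide in methanol is Z-selective, and in Z-ester 16 the cis C9 hydroxyl closes the α,β-unsaturated δ-lactone (the trans C10 hydroxyl cannot), with no stereocentre touched.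

**Step 11**
Reactants: 17 (+)-altholactone
Product: 18 O-TBS-altholactone
Conditions: TBSOTf, 2,6-lutidine, CH2Cl2, −78 to 0 °C
Reagents that add atoms: tert-butyldimethylsilyl triflate, CC(C)(C)[Si](C)(C)OS(=O)(=O)C(F)(F)F
Why: Silylation of the hindered secondary C10 hydroxyl under non-nucleophilic, weakly basic conditions that do not deprotonate the γ-position of the unsaturated lactone.

**Step 12**
Reactants: 5 (R)-cryptone; 18 O-TBS-altholactone
Product: 21 (2R,3R,3aR,7S,7aS)-3-(TBSO)-7-[(1R,5R)-2-oxo-5-isopropylcyclohex-3-en-1-yl]-2-phenylhexahydro-5H-furo[3,2-b]pyran-5-one, via lithium dienolate 19 (not isolated), via lithium lactone enolate 20 (not isolated)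
Conditions: LDA, THF, −78 °C; then 18, −78 °C; AcOH/THF quench at −78 °C
Reagents that add atoms: none
Why: Michael addition of the kinetic α′-enolate to the unsaturated δ-lactone forms C21–C22 with each partner under its own substrate control: the enolate reacts axially on the face anti to the isopropyl group (C22 R, trans-4,6) and the cis-fused lactone on its convex face, trans to the ring oxygen O19 (C21 S), a pairing that fits a synclinal open transition state; the cold quench protonates enolate 20 before it can close onto the enone.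

**Step 13**
Reactants: 21 enone
Product: 22 (2R,3R,3aR,7S,7aS)-3-(TBSO)-7-[(1R,2R,5R)-2-hydroxy-2-methyl-5-isopropylcyclohex-3-en-1-yl]-2-phenylhexahydro-5H-furo[3,2-b]pyran-5-one
Conditions: MeLi, CeCl3, THF, −78 °C; aq NH4Cl
Reagents that add atoms: methyllithium, [Li]C
Why: Organocerium 1,2-addition is non-basic (no enolisation at C22, no attack on the lactone) and the methyl group should enter anti to the bulky branch on the adjacent carbon, which places the new hydroxyl cis to C21 (C2 R).

**Step 14**
Reactants: 22 tertiary allylic alcohol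
Product: 25 (4S,4aR,6R,8aR)-4-[(2S,3R,4R,5R)-3,4-bis(TBSO)-5-phenyloxolan-2-yl]-6-isopropyl-8a-methyl-3,4,4a,5,6,8a-hexahydro-2H-chromen-2-one, via tertiary sodium alkoxide 23 (not isolated), via translactonised C9 alkoxide 24 (not isolated)
Conditions: NaH (1.1 equiv), THF, 0 °C to rt; then TBSCl, 0 °C to rt
Reagents that add atoms: tert-butyldimethylsilyl chloride, CC(C)(C)[Si](C)(C)Cl
Why: Intramolecular acyl transfer (translactonisation) from the secondary C9 oxygen to the tertiary C2 alkoxide through a six-membered tetrahedral intermediate is pulled towards the less basic, oxygen-flanked C9 alkoxide, which TBSCl captures while leaving tertiary alkoxides alone; the cis ring fusion follows from the C2 and C22 configurations already set.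

**Step 15**
Reactants: 25 cis-fused tertiary allylic δ-lactone
Product: 28 (1R,2S,3R,4R,7R)-3-[(2S,3R,4R,5R)-3,4-bis(TBSO)-5-phenyloxolan-2-yl]-5-methyl-7-isopropylbicyclo[2.2.2]oct-5-ene-2-carboxylic acid, via silyl ketene acetal 26 (not isolated), via silyl ester 27 (not isolated)
Conditions: LDA, TBSCl, HMPA, THF, −78 °C to rt; toluene, 110 °C; then AcOH/THF/H2O, rt
Reagents that add atoms: none
Why: LDA/TBSCl converts the lactone (only C5 is enolisable) into cyclic silyl ketene acetal 26, whose enol ether C5=C6–O8 and allyl unit C2–C3=C4 undergo a concerted suprafacial [3,3] shift that forms C4–C5 and C2=C3 as the C2–O8 tether breaks, giving silyl ester 27 and, after mild hydrolysis, acid 28. The closest known reaction type is the Ireland–Claisen rearrangement of silyl ketene acetals of 6-alkenyl δ-lactones to cyclohexenecarboxylic acids, which likewise must pass through a boat. The six-membered carbocycle C2–C3–C4–C5–C21–C22 closes by this pericyclic bond formation across the 1,4-positions (C22 and C4) of the cyclohexene, turning the lactone into the third bridge of the bicyclo[2.2.2]octene, with the C21–C22 link holding the six reacting atoms in a boat shaped like a bicyclo[2.2.2]octane. C4 is set because C5 can only arrive on the face of the allyl unit that carried O8 at C2, which the cis ring fusion puts on the side of C21; C5 is set because the ring-locked ketene acetal keeps C6 bound to O8 above C2 in the boat, so the carboxyl ends over the new C2=C3 bond (endo), as in the target. The step needs the rearrangement to win over ionisation or elimination at the tertiary allylic C2–O bond, which the basic, non-ionising conditions and the driving force of C=O formation should secure.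

**Step 16**
Reactants: 28 bis-TBS acid
Product: 29 (1R,2S,3R,4R,7R)-3-[(2S,3S,4S,5R)-3,4-dihydroxy-5-phenyloxolan-2-yl]-5-methyl-7-isopropylbicyclo[2.2.2]oct-5-ene-2-carboxylic acid
Conditions: HF·pyridine, pyridine, THF, 0 °C to rt
Reagents that add atoms: none
Why: Fluoride cleavage of both secondary silyl ethers under pyridine-buffered conditions, mild enough not to protonate the trisubstituted alkene next to the endo carboxylic acid.

**Step 17**
Reactants: 29 dihydroxy acid
Product: 30 target CNP0249919.1
Conditions: DCC, DMAP (cat.), CH2Cl2 (high dilution), 0 °C to rt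
Reagents that add atoms: none
Why: Steglich lactonisation under basic activation (strong acid would add the endo acid across C2=C3); the C9 hydroxyl, cis to C21 on the tetrahydrofuran, closes the six-membered lactone, whereas the trans C10 hydroxyl could only give a strained seven-membered ring.

**Compound list**
1 | isovaleraldehyde | CC(C)CC=O | starting material
2 | methyl vinyl ketone | CC(=O)C=C | starting material
3 | (R)-2-isopropyl-5-oxohexanal | O=C[C@@H](C(C)C)CCC(C)=O | intermediate
4 | (4R)-3-hydroxy-4-isopropylcyclohexan-1-one (carbinol centre undefined) | O=C1CC(O)[C@@H](C(C)C)CC1 | intermediate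
5 | (R)-cryptone, (R)-4-isopropylcyclohex-2-en-1-one | O=C1C=C[C@@H](C(C)C)CC1 | intermediate
6 | 1,2:5,6-di-O-isopropylidene-α-D-glucofuranose (diacetone-D-glucose) | CC1(C)O[C@H]2O[C@H]([C@H]3COC(C)(C)O3)[C@H](O)[C@H]2O1 | starting material
7 | 1,2:5,6-di-O-isopropylidene-3-O-(2-naphthylmethyl)-α-D-glucofuranose | CC1(C)O[C@H]2O[C@H]([C@H]3COC(C)(C)O3)[C@H](OCc3ccc4ccccc4c3)[C@H]2O1 | intermediate
8 | 1,2-O-isopropylidene-3-O-(2-naphthylmethyl)-α-D-glucofuranose | CC1(C)O[C@H]2O[C@H]([C@H](O)CO)[C@H](OCc3ccc4ccccc4c3)[C@H]2O1 | intermediate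
9 | 1,2-O-isopropylidene-3-O-(2-naphthylmethyl)-α-D-xylo-pentodialdo-1,4-furanose | CC1(C)O[C@H]2O[C@H](C=O)[C@H](OCc3ccc4ccccc4c3)[C@H]2O1 | intermediate
10 | (5S)-1,2-O-isopropylidene-3-O-(2-naphthylmethyl)-5-C-phenyl-α-D-xylofuranose (L-ido-type carbinol) | CC1(C)O[C@H]2O[C@H]([C@@H](O)c3ccccc3)[C@H](OCc3ccc4ccccc4c3)[C@H]2O1 | intermediate
11 | 5-O-mesylate of 10 | CC1(C)O[C@H]2O[C@H]([C@@H](OS(C)(=O)=O)c3ccccc3)[C@H](OCc3ccc4ccccc4c3)[C@H]2O1 | intermediate
12 | (5S)-5-O-mesyl-3-O-(2-naphthylmethyl)-5-C-phenyl-aldehydo-D-xylose dimethyl acetal | COC(OC)[C@H](O)[C@@H](OCc1ccc2ccccc2c1)[C@H](O)[C@@H](OS(C)(=O)=O)c1ccccc1 | intermediate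
13 | (2R,3R,4S,5R)-5-(dimethoxymethyl)-4-(2-naphthylmethoxy)-2-phenyloxolan-3-ol | COC(OC)[C@@H]1O[C@H](c2ccccc2)[C@@H](O)[C@@H]1OCc1ccc2ccccc2c1 | intermediate
14 | (2R,3S,4S,5R)-2-(dimethoxymethyl)-5-phenyloxolane-3,4-diol | COC(OC)[C@@H]1O[C@H](c2ccccc2)[C@@H](O)[C@@H]1O | intermediate
15 | (2R,3S,4S,5R)-3,4-dihydroxy-5-phenyloxolane-2-carbaldehyde | O=C[C@@H]1O[C@H](c2ccccc2)[C@@H](O)[C@@H]1O | intermediate
16 | methyl (Z)-3-[(2S,3S,4S,5R)-3,4-dihydroxy-5-phenyloxolan-2-yl]prop-2-enoate | COC(=O)/C=C\[C@@H]1O[C@H](c2ccccc2)[C@@H](O)[C@@H]1O | intermediate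
17 | (+)-altholactone, (2R,3R,3aS,7aS)-3-hydroxy-2-phenyl-2,3,3a,7a-tetrahydro-5H-furo[3,2-b]pyran-5-one | O=C1C=C[C@@H]2O[C@H](c3ccccc3)[C@@H](O)[C@@H]2O1 | intermediate
18 | O-TBS-altholactone, (2R,3R,3aR,7aS)-3-(tert-butyldimethylsilyloxy)-2-phenyl-2,3,3a,7a-tetrahydro-5H-furo[3,2-b]pyran-5-one | O=C1C=C[C@@H]2O[C@H](c3ccccc3)[C@@H](O[Si](C)(C)C(C)(C)C)[C@@H]2O1 | intermediate
19 | lithium (R)-4-isopropylcyclohexa-1,5-dien-1-olate (kinetic dienolate of 5) | [Li]OC1=CC[C@H](C(C)C)C=C1 | intermediate
20 | lithium lactone enolate of adduct 21 | O=C1C=C[C@@H](C(C)C)C[C@@H]1[C@@H]2C=C(O[Li])O[C@H]3[C@H](O[Si](C)(C)C(C)(C)C)[C@@H](c4ccccc4)O[C@@H]23 | intermediate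
21 | Michael adduct, (2R,3R,3aR,7S,7aS)-3-(TBSO)-7-[(1R,5R)-2-oxo-5-isopropylcyclohex-3-en-1-yl]-2-phenylhexahydro-5H-furo[3,2-b]pyran-5-one | O=C1C=C[C@@H](C(C)C)C[C@@H]1[C@@H]2CC(=O)O[C@H]3[C@H](O[Si](C)(C)C(C)(C)C)[C@@H](c4ccccc4)O[C@@H]23 | intermediate
22 | tertiary allylic alcohol, 7-[(1R,2R,5R)-2-hydroxy-2-methyl-5-isopropylcyclohex-3-en-1-yl] analogue of 21 (hydroxyl cis to the lactone branch) | C[C@@]1(O)C=C[C@@H](C(C)C)C[C@@H]1[C@@H]2CC(=O)O[C@H]3[C@H](O[Si](C)(C)C(C)(C)C)[C@@H](c4ccccc4)O[C@@H]23 | intermediate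
23 | sodium tertiary alkoxide of 22 | C[C@@]1([O-])C=C[C@@H](C(C)C)C[C@@H]1[C@@H]2CC(=O)O[C@H]3[C@H](O[Si](C)(C)C(C)(C)C)[C@@H](c4ccccc4)O[C@@H]23.[Na+] | intermediate
24 | sodium C9 alkoxide of the translactonised cis-fused chromenone (C10 still TBS-protected) | C[C@@]12C=C[C@@H](C(C)C)C[C@@H]1[C@H](CC(=O)O2)[C@@H]3O[C@H](c4ccccc4)[C@@H](O[Si](C)(C)C(C)(C)C)[C@@H]3[O-].[Na+] | intermediate
25 | (4S,4aR,6R,8aR)-4-[(2S,3R,4R,5R)-3,4-bis(TBSO)-5-phenyloxolan-2-yl]-6-isopropyl-8a-methyl-3,4,4a,5,6,8a-hexahydro-2H-chromen-2-one | C[C@@]12C=C[C@@H](C(C)C)C[C@@H]1[C@H](CC(=O)O2)[C@@H]3O[C@H](c4ccccc4)[C@@H](O[Si](C)(C)C(C)(C)C)[C@@H]3O[Si](C)(C)C(C)(C)C | intermediate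
26 | cyclic TBS ketene acetal of 25 (C5=C6) | C[C@@]12C=C[C@@H](C(C)C)C[C@@H]1[C@H](C=C(O[Si](C)(C)C(C)(C)C)O2)[C@@H]3O[C@H](c4ccccc4)[C@@H](O[Si](C)(C)C(C)(C)C)[C@@H]3O[Si](C)(C)C(C)(C)C | intermediate
27 | TBS ester of acid 28 | CC1=C[C@@H]2[C@H](C(=O)O[Si](C)(C)C(C)(C)C)[C@H]([C@@H]3O[C@H](c4ccccc4)[C@@H](O[Si](C)(C)C(C)(C)C)[C@@H]3O[Si](C)(C)C(C)(C)C)[C@H]1C[C@@H]2C(C)C | intermediate
28 | (1R,2S,3R,4R,7R)-3-[(2S,3R,4R,5R)-3,4-bis(TBSO)-5-phenyloxolan-2-yl]-5-methyl-7-isopropylbicyclo[2.2.2]oct-5-ene-2-carboxylic acid (carboxyl and oxolanyl both syn to the alkene bridge) | CC1=C[C@@H]2[C@H](C(=O)O)[C@H]([C@@H]3O[C@H](c4ccccc4)[C@@H](O[Si](C)(C)C(C)(C)C)[C@@H]3O[Si](C)(C)C(C)(C)C)[C@H]1C[C@@H]2C(C)C | intermediate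
29 | (1R,2S,3R,4R,7R)-3-[(2S,3S,4S,5R)-3,4-dihydroxy-5-phenyloxolan-2-yl]-5-methyl-7-isopropylbicyclo[2.2.2]oct-5-ene-2-carboxylic acid | CC1=C[C@@H]2[C@H](C(=O)O)[C@H]([C@@H]3O[C@H](c4ccccc4)[C@@H](O)[C@@H]3O)[C@H]1C[C@@H]2C(C)C | intermediate
30 | target CNP0249919.1: altholactone-type furo-pyranone cis-fused through C5–C21 to the bicyclo[2.2.2]octene, lactone carbonyl and oxolane carbon syn to the C2=C3 bridge (SMILES numbering 4R,5S,9S,10R,12R,20S,21R,22R,24R) | CC1=C[C@@H]2[C@@H]3C(=O)O[C@H]4[C@H](O)[C@@H](c5ccccc5)O[C@H]4[C@@H]3[C@H]1C[C@@H]2C(C)C | target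

**Step count**
Total: 17 steps. Longest linear sequence: 15 steps (steps 3–17, from diacetone-D-glucose); the cryptone branch (steps 1–2) joins at step 12.

**Steps most likely to fail**

1. Step 15 (key step). The ketene acetal may be unable to fold into the cage-like boat, so that on heating elimination of the tertiary allylic carboxylate (diene formation) or simple desilylation outruns the [3,3] shift. Fallback, from 17 to 30: (+)-altholactone 17 is heated with commercial (R)-α-phellandrene (CC1=CC[C@H](C(C)C)C=C1, excess) in toluene at 110 °C in a sealed tube. This is a Diels–Alder reaction of a 2-substituted cyclohexadiene with an unsaturated lactone, expected to be endo, "para" (C5 to C4, C21 to C22), anti to the isopropyl group on the diene and on the convex face of the lactone, and it should give 30 directly. It forms the C4–C5 and C21–C22 bonds by cycloaddition instead of by the sigmatropic shift.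

2. Step 12. The first-formed lactone enolate may close onto the enone in a second Michael reaction, or proton transfer may take over (deprotonation at the γ-position C20 with opening of the tetrahydrofuran, or equilibration at C22). Fallback, from 5 to 21: cryptone is condensed with N,N-dimethylhydrazine (AcOH cat., EtOH) to the N,N-dimethylhydrazone of (R)-cryptone F1, whose C=N–C=C unit is not a Michael acceptor. Kinetic α′-lithiation (LDA, THF, −78 °C) and aza-enolate conjugate addition to 18 should give the hydrazone adduct F2 with the same facial preferences. Mild hydrolysis (aq oxalic acid/Et2O, or CuCl2 in buffered aq THF) returns enone 21.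

3. Step 14. Acyl transfer may stop on the side of the secondary lactone, or silylation of the tertiary alkoxide may outrun it. Fallback, from 22 to 25: the lactone of 22 is saponified (LiOH, THF/H2O) to the lithium carboxylate of the seco acid F3. TBSCl/imidazole in DMF silylates the C9 hydroxyl and the carboxylate but not the tertiary alcohol, giving the silyl ester F4. Aqueous K2CO3/MeOH cleaves the silyl ester to the seco acid F5, which is closed onto the tertiary allylic hydroxyl by Yamaguchi lactonisation (2,4,6-trichlorobenzoyl chloride, Et3N; then DMAP, toluene) to give 25.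

**Further compounds**
F0 | step 15 | none | none
F1 | step 12 | N,N-dimethylhydrazone of (R)-cryptone (C=N geometry not defined) | CN(C)N=C1C=C[C@@H](C(C)C)CC1
F2 | step 12 | N,N-dimethylhydrazone of Michael adduct 21 (C=N geometry not defined) | CN(C)N=C1C=C[C@@H](C(C)C)C[C@@H]1[C@@H]2CC(=O)O[C@H]3[C@H](O[Si](C)(C)C(C)(C)C)[C@@H](c4ccccc4)O[C@@H]23
F3 | step 14 | lithium carboxylate of the ring-opened seco acid of 22 (C2 and C9 hydroxyls free, C10 OTBS) | C[C@@]1(O)C=C[C@@H](C(C)C)C[C@@H]1[C@H](CC(=O)[O-])[C@@H]2O[C@H](c3ccccc3)[C@@H](O[Si](C)(C)C(C)(C)C)[C@@H]2O.[Li+]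
F4 | step 14 | TBS ester of the 3,4-bis(TBSO) seco acid (tertiary hydroxyl free) | C[C@@]1(O)C=C[C@@H](C(C)C)C[C@@H]1[C@H](CC(=O)O[Si](C)(C)C(C)(C)C)[C@@H]2O[C@H](c3ccccc3)[C@@H](O[Si](C)(C)C(C)(C)C)[C@@H]2O[Si](C)(C)C(C)(C)C
F5 | step 14 | 3,4-bis(TBSO) seco acid (tertiary hydroxyl free) | C[C@@]1(O)C=C[C@@H](C(C)C)C[C@@H]1[C@H](CC(=O)O)[C@@H]2O[C@H](c3ccccc3)[C@@H](O[Si](C)(C)C(C)(C)C)[C@@H]2O[Si](C)(C)C(C)(C)C
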